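**Retrosynthetic overview**

1. Target ⇐ triol 22 ⇐ 6β-hydroxy-7-ketone 20 ⇐ diosphenol 17: the 6β- and 7α-oxygens and the trans ring fusion are set last, on a ring B held at the 6,7-dione level.
2. Ring A (C4–C5 bond) ⇐ radical (MHAT/Giese) closure of the prenyl chain onto C5 of the monocyclic 2-silyloxycyclohexa-2,5-dienone 14.
3. Ring B ⇐ [3+3] annulation of keto aldehyde 10 with 1-silyloxybutan-2-one 12: aldol condensation C6→C5 and aldol condensation C8→C9 in one flask (forms C5–C6 and C8=C9).
4. Enabling feature: C10 is quaternary and sits between the C5 aldehyde and the C9 ketone, so 10 is a non-enolisable, non-aromatisable 1,3-dielectrophile; the C7 carbonyl makes C6 (oxygen-bearing) and C8 (methyl-bearing) a 1,3-dinucleophile that maps onto ring B atom for atom.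
5. 10 ⇐ geraniol (C1–C5, C10, C18–C20; C10 set by Sharpless epoxidation and alkynylalane opening) + two acetylene carbons (C9, C11) + Z-bromo ester 8 (C12–C16). Rings are formed in the order B, then A.

Key step: step 9

Remark: labdane numbering (C1–C20) is used for the skeletal carbons of all intermediates; geraniol, 4-methylfuran-2(5H)-one and 1-hydroxybutan-2-one are taken as the commercial starting materials.

**Step 1**
Reactants: 1 geraniol
Product: 2 [(2R,3R)-3-methyl-3-(4-methylpent-3-en-1-yl)oxiran-2-yl]methanol
Conditions: Ti(OiPr)4 (5 mol%), D-(−)-diethyl tartrate (6 mol%), t-BuOOH, 4 Å MS, CH2Cl2, −20 °C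
Reagents that add atoms: tert-butyl hydroperoxide CC(C)(C)OO
Why: Sharpless asymmetric epoxidation with the D-tartrate-derived titanium catalyst delivers oxygen to the face of the allylic 2,3-alkene that gives the (2R,3R)-epoxide, while the remote trisubstituted alkene, which has no directing hydroxyl, is left untouched.

**Step 2**
Reactants: 2 [(2R,3R)-3-methyl-3-(4-methylpent-3-en-1-yl)oxiran-2-yl]methanol
Product: 4 (2S,3R)-3-ethynyl-3,7-dimethyloct-6-ene-1,2-diol, via silylalkyne diol 3 (not isolated)
Conditions: Me3SiC≡CH, n-BuLi, then Et2AlCl (gives Et2AlC≡CSiMe3, 3 equiv), toluene, 0 → 25 °C; then K2CO3, MeOH, 25 °C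
Reagents that add atoms: (trimethylsilyl)acetylene C#C[Si](C)(C)C
Why: The aluminium alkoxide of the epoxy alcohol directs a second alkynylalane to the more substituted epoxide carbon in an SN2-type opening with inversion (regioselective organoaluminium opening of a 2,3-epoxy alcohol), which creates the quaternary stereocentre that becomes C10 in the required absolute configuration, and carbonate methanolysis then removes the alkynyl silyl group.

**Step 3**
Reactants: 4 (2S,3R)-3-ethynyl-3,7-dimethyloct-6-ene-1,2-diol
Product: 5 (3S,4S)-4,5-dihydroxy-3-methyl-3-(4-methylpent-3-en-1-yl)pentan-2-one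
Conditions: HgSO4 (5 mol%), dilute H2SO4, aq. THF, 40 °C
Reagents that add atoms: water O
Why: Mercury-catalysed Markovnikov hydration of the terminal alkyne (Kucherov reaction) gives the methyl ketone whose carbonyl carbon is C9, the trisubstituted alkene being much less reactive than the alkyne under these conditions.

**Step 4**
Reactants: 5 (3S,4S)-4,5-dihydroxy-3-methyl-3-(4-methylpent-3-en-1-yl)pentan-2-one
Product: 6 (3S)-3-[(4S)-2,2-dimethyl-1,3-dioxolan-4-yl]-3,7-dimethyloct-6-en-2-one
Conditions: Me2C(OMe)2, PPTS (cat.), CH2Cl2, 25 °C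
Reagents that add atoms: 2,2-dimethoxypropane COC(C)(C)OC
Why: Acid-catalysed transketalisation protects the 1,2-diol as its acetonide, so that the methyl ketone is the only acidic site in the enolate alkylation that follows.

**Step 5**
Reactants: 7 4-methylfuran-2(5H)-one
Product: 8 methyl (2Z)-4-bromo-3-methylbut-2-enoate
Conditions: anhydrous HBr, MeOH, 0 → 25 °C
Reagents that add atoms: hydrogen bromide Br; methanol CO
Why: Acid-promoted alkyl–oxygen cleavage of the butenolide by bromide at its allylic CH2–O carbon followed by Fischer esterification (the classical hydrogen bromide/alcohol ring opening of lactones) gives the 4-bromo enoate with the Z geometry fixed by the former ring.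

**Step 6**
Reactants: 6 (3S)-3-[(4S)-2,2-dimethyl-1,3-dioxolan-4-yl]-3,7-dimethyloct-6-en-2-one; 8 methyl (2Z)-4-bromo-3-methylbut-2-enoate
Product: 9 methyl (2Z,7S)-7-[(4S)-2,2-dimethyl-1,3-dioxolan-4-yl]-3,7,11-trimethyl-6-oxododeca-2,10-dienoate
Conditions: LDA, THF, −78 °C; then 8, −78 → −30 °C
Reagents that add atoms: none
Why: The methyl group is the only enolisable position of ketone 6 (the other α-carbon is quaternary), so kinetic deprotonation and SN2 alkylation of the lithium enolate by the allylic bromide form the C11–C12 bond without touching the Z-alkene.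

**Step 7**
Reactants: 9 methyl (2Z,7S)-7-[(4S)-2,2-dimethyl-1,3-dioxolan-4-yl]-3,7,11-trimethyl-6-oxododeca-2,10-dienoate
Product: 10 methyl (2Z,7S)-7-formyl-3,7,11-trimethyl-6-oxododeca-2,10-dienoate
Conditions: H5IO6, EtOAc, 25 °C
Reagents that add atoms: none
Why: Periodic acid hydrolyses the terminal acetonide and cleaves the liberated glycol in the same flask (Malaprade-type oxidative cleavage), unveiling the C5 aldehyde next to the quaternary carbon, which cannot epimerise.

**Step 8**
Reactants: 11 1-hydroxybutan-2-one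
Product: 12 1-[(tert-butyldimethylsilyl)oxy]butan-2-one
Conditions: TBSCl, imidazole, CH2Cl2, 0 → 25 °C
Reagents that add atoms: tert-butyldimethylsilyl chloride CC(C)(C)[Si](C)(C)Cl
Why: Standard silylation of the primary alcohol blocks the hydroxyl, so that C6 enters ring B as an enol silyl ether and cannot become a free ketone during the annulation.

**Step 9**
Reactants: 10 methyl (2Z,7S)-7-formyl-3,7,11-trimethyl-6-oxododeca-2,10-dienoate; 12 1-[(tert-butyldimethylsilyl)oxy]butan-2-one
Product: 14 methyl (2Z)-5-[(6S)-4-[(tert-butyldimethylsilyl)oxy]-2,6-dimethyl-6-(4-methylpent-3-en-1-yl)-3-oxocyclohexa-1,4-dien-1-yl]-3-methylpent-2-enoate, via acyclic silyloxy enone 13 (not isolated)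
Conditions: pyrrolidine (0.3 equiv), AcOH (0.3 equiv), 4 Å MS, toluene, 25 → 80 °C
Reagents that add atoms: none
Why: Proposed new method: pyrrolidinium acetate turns the non-enolisable C5 aldehyde of 10 into an iminium ion that is attacked by the enamine of 12 at its oxygen-bearing methylene C6, and loss of the amine gives enone 13 (bond C5–C6); the ethyl α-carbon C8 of 13, now the only enolisable position next to C7, then adds as enamine or enol to the C9 ketone in a 6-(enolendo)-exo-trig aldol closure of ring B, and dehydration gives the tetrasubstituted C8=C9 bond. The closest known reaction type is the amine-salt-mediated [3+3] cyclohexadienone annulation of 2,2-disubstituted 3-oxo-aldehydes with simple ketones (aldol condensation followed by intramolecular aldol condensation); new here is the α-silyloxy ketone as the three-carbon partner, which delivers ring B directly at the diosphenol oxidation level with the C8 methyl and the side chain in place. No new stereocentre is formed, and the quaternary C10 set in step 2 passes through unchanged because it carries no acidic hydrogen. The step needs regioselectivity twice (C6 rather than C8 must meet the aldehyde, and C8 rather than C11 must close onto a ketone): the oxygen substituent makes C6 the more enolisable site and the aldehyde is the more electrophilic carbonyl, the E and Z isomers of 13 interconvert by reversible amine addition, and only the C8→C9 closure leads to the stable cross-conjugated 2,5-dienone, whereas the C11→C7 closure would give a less stable linear dienone in a reversible manifold.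

**Step 10**
Reactants: 14 methyl (2Z)-5-[(6S)-4-[(tert-butyldimethylsilyl)oxy]-2,6-dimethyl-6-(4-methylpent-3-en-1-yl)-3-oxocyclohexa-1,4-dien-1-yl]-3-methylpent-2-enoate
Product: 15 methyl (13Z)-6-[(tert-butyldimethylsilyl)oxy]-7-oxolabda-8,13-dien-15-oate (C5 and C6 not controlled)
Conditions: Fe(acac)3 (0.5 equiv), PhSiH3, EtOH/(CH2OH)2, 60 °C
Reagents that add atoms: none
Why: Hydrogen-atom transfer from an iron hydride to the electron-rich trisubstituted alkene (MHAT-initiated Giese cyclisation, a reductive olefin–enone coupling) gives the tertiary C4 radical, which closes ring A by 6-exo-trig addition to C5, the unsubstituted β-carbon of the silyloxy-enone, the enoate and the tetrasubstituted enone not being hydrogen-atom acceptors; the tether can reach only one face, so a cis ring fusion is expected, but the configurations at C5 and C6 are erased in the next step.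

**Step 11**
Reactants: 15 methyl (13Z)-6-[(tert-butyldimethylsilyl)oxy]-7-oxolabda-8,13-dien-15-oate
Product: 17 methyl (13Z)-6-hydroxy-7-oxolabda-5,8,13-trien-15-oate, via α-ketol 16 (not isolated)
Conditions: TBAF, THF, 0 °C; then Dess–Martin periodinane, NaHCO3, CH2Cl2, 25 °C
Reagents that add atoms: none
Why: Fluoride removes the silyl group and Dess–Martin oxidation of the resulting α-ketol gives the 1,2-dione, which enolises towards C5 to the diosphenol, so that C5 and C6 both become trigonal again.

**Step 12**
Reactants: 17 methyl (13Z)-6-hydroxy-7-oxolabda-5,8,13-trien-15-oate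
Product: 19 methyl (13Z)-6β,7ξ-dihydroxylabda-8,13-dien-15-oate, via 7-hydroxy-6-ketone 18 (not isolated)
Conditions: NaBH4 (excess), MeOH/THF, −20 → 0 °C
Reagents that add atoms: none
Why: Borohydride reduces the C7 carbonyl, the enol left behind ketonises by protonation of C5 on the α face anti to the axial methyl groups on C10 and C4 (the trans ring fusion, also reachable by epimerisation next to the 6-ketone), and hydride then attacks the C6 ketone of 18 from the same open α face to give the axial 6β-alcohol, the C7 carbinol being left as a mixture that converges in the next step.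

**Step 13**
Reactants: 19 methyl (13Z)-6β,7ξ-dihydroxylabda-8,13-dien-15-oate
Product: 20 methyl (13Z)-6β-hydroxy-7-oxolabda-8,13-dien-15-oate
Conditions: MnO2 (activated), CH2Cl2, 25 °C
Reagents that add atoms: none
Why: Activated MnO2 oxidises only the allylic C7 alcohol, so both C7 epimers converge on the 6β-hydroxy enone.

**Step 14**
Reactants: 20 methyl (13Z)-6β-hydroxy-7-oxolabda-8,13-dien-15-oate
Product: 21 methyl (13Z)-6β,7α-dihydroxylabda-8,13-dien-15-oate
Conditions: Me4NBH(OAc)3, AcOH/MeCN, −20 °C
Reagents that add atoms: none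
Why: In the hydroxyl-directed triacetoxyborohydride reduction (Evans–Saksena type) the 6β-alkoxyborohydride delivers hydride intramolecularly to the β face of the neighbouring C7 ketone, which places the new hydroxyl on the α face, trans to the 6β-hydroxyl.

**Step 15**
Reactants: 21 methyl (13Z)-6β,7α-dihydroxylabda-8,13-dien-15-oate
Product: 22 (13Z)-labda-8,13-diene-6β,7α,15-triol
Conditions: DIBAL-H (i-Bu2AlH, 5 equiv), CH2Cl2, −78 °C; Rochelle salt work-up
Reagents that add atoms: none
Why: DIBAL-H reduces the conjugated methyl ester by 1,2-addition to the Z-allylic alcohol without affecting the isolated alkenes or the alkene geometry.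

**Step 16**
Reactants: 22 (13Z)-labda-8,13-diene-6β,7α,15-triol
Product: 23 (5S,6S,7S,10S,13Z)-6-hydroxylabda-8,13-diene-7,15-diyl diacetate (6β-hydroxy-7α,15-diacetoxy; target)
Conditions: Ac2O, pyridine, 0 → 25 °C
Reagents that add atoms: acetic anhydride CC(=O)OC(C)=O
Why: Acetic anhydride in pyridine acylates the primary allylic C15 hydroxyl and the allylic 7α-hydroxyl, whereas the 6β-hydroxyl, syn-axial to the methyl groups on C4 and C10, is too hindered to react under these mild conditions.

**Compound list**

1 | geraniol, (2E)-3,7-dimethylocta-2,6-dien-1-ol | CC(C)=CCC/C(C)=C/CO | starting material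
2 | [(2R,3R)-3-methyl-3-(4-methylpent-3-en-1-yl)oxiran-2-yl]methanol | OC[C@H]1O[C@]1(C)CCC=C(C)C | intermediate
3 | (2S,3R)-3,7-dimethyl-3-[(trimethylsilyl)ethynyl]oct-6-ene-1,2-diol (silylalkyne diol) | OC[C@@H](O)[C@](C)(CCC=C(C)C)C#C[Si](C)(C)C | intermediate
4 | (2S,3R)-3-ethynyl-3,7-dimethyloct-6-ene-1,2-diol | OC[C@@H](O)[C@](C)(CCC=C(C)C)C#C | intermediate
5 | (3S,4S)-4,5-dihydroxy-3-methyl-3-(4-methylpent-3-en-1-yl)pentan-2-one | OC[C@@H](O)[C@](C)(CCC=C(C)C)C(C)=O | intermediate
6 | (3S)-3-[(4S)-2,2-dimethyl-1,3-dioxolan-4-yl]-3,7-dimethyloct-6-en-2-one | CC1(C)OC[C@@H](O1)[C@](C)(CCC=C(C)C)C(C)=O | intermediate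
7 | 4-methylfuran-2(5H)-one | CC1=CC(=O)OC1 | starting material
8 | methyl (2Z)-4-bromo-3-methylbut-2-enoate | COC(=O)/C=C(/C)CBr | intermediate
9 | methyl (2Z,7S)-7-[(4S)-2,2-dimethyl-1,3-dioxolan-4-yl]-3,7,11-trimethyl-6-oxododeca-2,10-dienoate | CC1(C)OC[C@@H](O1)[C@](C)(CCC=C(C)C)C(=O)CC/C(C)=C\C(=O)OC | intermediate
10 | methyl (2Z,7S)-7-formyl-3,7,11-trimethyl-6-oxododeca-2,10-dienoate | O=C[C@](C)(CCC=C(C)C)C(=O)CC/C(C)=C\C(=O)OC | intermediate
11 | 1-hydroxybutan-2-one | CCC(=O)CO | starting material
12 | 1-[(tert-butyldimethylsilyl)oxy]butan-2-one | CCC(=O)CO[Si](C)(C)C(C)(C)C | intermediate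
13 | methyl (2Z,7S)-7-{2-[(tert-butyldimethylsilyl)oxy]-3-oxopent-1-en-1-yl}-3,7,11-trimethyl-6-oxododeca-2,10-dienoate (acyclic silyloxy enone; new alkene E/Z not fixed) | CCC(=O)C(O[Si](C)(C)C(C)(C)C)=C[C@](C)(CCC=C(C)C)C(=O)CC/C(C)=C\C(=O)OC | intermediate
14 | methyl (2Z)-5-[(6S)-4-[(tert-butyldimethylsilyl)oxy]-2,6-dimethyl-6-(4-methylpent-3-en-1-yl)-3-oxocyclohexa-1,4-dien-1-yl]-3-methylpent-2-enoate | CC1=C(CC/C(C)=C\C(=O)OC)[C@@](C)(CCC=C(C)C)C=C(O[Si](C)(C)C(C)(C)C)C1=O | intermediate
15 | methyl (13Z)-6-[(tert-butyldimethylsilyl)oxy]-7-oxolabda-8,13-dien-15-oate (10β-methyl; C5 and C6 not controlled, cis ring fusion expected) | COC(=O)/C=C(/C)CCC1=C(C)C(=O)C(O[Si](C)(C)C(C)(C)C)C2C(C)(C)CCC[C@]12C | intermediate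
16 | methyl (13Z)-6-hydroxy-7-oxolabda-8,13-dien-15-oate (α-ketol; C5 and C6 not controlled) | COC(=O)/C=C(/C)CCC1=C(C)C(=O)C(O)C2C(C)(C)CCC[C@]12C | intermediate
17 | methyl (13Z)-6-hydroxy-7-oxolabda-5,8,13-trien-15-oate (diosphenol, 10β-methyl) | COC(=O)/C=C(/C)CCC1=C(C)C(=O)C(O)=C2C(C)(C)CCC[C@]12C | intermediate
18 | methyl (13Z)-7ξ-hydroxy-6-oxolabda-8,13-dien-15-oate (5α-H, trans-fused; C7 epimers) | COC(=O)/C=C(/C)CCC1=C(C)C(O)C(=O)[C@H]2C(C)(C)CCC[C@]12C | intermediate
19 | methyl (13Z)-6β,7ξ-dihydroxylabda-8,13-dien-15-oate (C7 epimers) | COC(=O)/C=C(/C)CCC1=C(C)C(O)[C@@H](O)[C@H]2C(C)(C)CCC[C@]12C | intermediate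
20 | methyl (13Z)-6β-hydroxy-7-oxolabda-8,13-dien-15-oate | COC(=O)/C=C(/C)CCC1=C(C)C(=O)[C@@H](O)[C@H]2C(C)(C)CCC[C@]12C | intermediate
21 | methyl (13Z)-6β,7α-dihydroxylabda-8,13-dien-15-oate | COC(=O)/C=C(/C)CCC1=C(C)[C@H](O)[C@@H](O)[C@H]2C(C)(C)CCC[C@]12C | intermediate
22 | (13Z)-labda-8,13-diene-6β,7α,15-triol | OC/C=C(/C)CCC1=C(C)[C@H](O)[C@@H](O)[C@H]2C(C)(C)CCC[C@]12C | intermediate
23 | (5S,6S,7S,10S,13Z)-6-hydroxylabda-8,13-diene-7,15-diyl diacetate | CC(=O)OC/C=C(/C)CCC1=C(C)[C@H](OC(C)=O)[C@@H](O)[C@H]2C(C)(C)CCC[C@]12C | target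

**Step count and risks**

Total step count: 16. Longest linear sequence: 14 steps (steps 1–4, 6, 7 and 9–16, from geraniol).

Steps most likely to fail:

Step 9 (Proposed new method). The first condensation may take place at C8 instead of C6 of 12. The amine may also deformylate keto aldehyde 10, or the enol silyl ether may be lost before ring closure so that other aldol closures compete. The fallback uses known chemistry, is stepwise and regiodefined, and sets out from 10 and 12. Soft enolisation of 12 (TBSOTf, Et3N, CH2Cl2) gives (Z)-1,2-bis[(tert-butyldimethylsilyl)oxy]but-1-ene F1. Its BF3·OEt2-mediated Mukaiyama aldol addition to the aldehyde of 10 gives methyl (2Z,7S)-7-{2-[(tert-butyldimethylsilyl)oxy]-1-hydroxy-3-oxopentyl}-3,7,11-trimethyl-6-oxododeca-2,10-dienoate F2, in which the C5–C6 bond is fixed at the oxygen-bearing carbon. Mesylation and elimination (MsCl, Et3N, then DBU) give enone 13 as an isolated compound. Its intramolecular aldol condensation (pyrrolidinium acetate or t-BuOK) closes C8=C9, and the fallback comes back to the route at 14.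

Step 10. The tertiary radical may be reduced before it closes onto the hindered C5, so that the alkene is merely hydrogenated, or the enol silyl ether may be solvolysed in the protic medium. The fallback sets out from 14. Markovnikov addition of HCl (CH2Cl2, −40 °C) to the trisubstituted alkene gives the tertiary chloride methyl (2Z)-5-[(6S)-4-[(tert-butyldimethylsilyl)oxy]-6-(4-chloro-4-methylpentyl)-2,6-dimethyl-3-oxocyclohexa-1,4-dien-1-yl]-3-methylpent-2-enoate F3. Its C4 radical is then generated in an aprotic tin hydride chain (Bu3SnH, AIBN, benzene, 80 °C) and cyclises in the same 6-exo mode; the fallback comes back to the route at 15.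

Step 14. Ligand exchange at the hindered axial 6β-hydroxyl may be slow, so that the reduction loses its facial selectivity. The fallback sets out from 20 and replaces directed delivery by inversion. Luche reduction (NaBH4, CeCl3, MeOH), with hydride attack from the open α face, gives methyl (13Z)-6β,7β-dihydroxylabda-8,13-dien-15-oate F4. Mitsunobu inversion at the allylic C7 (4-nitrobenzoic acid, PPh3, DIAD) gives methyl (13Z)-6β-hydroxy-7α-(4-nitrobenzoyloxy)labda-8,13-dien-15-oate F5. Methanolysis (K2CO3, MeOH) then comes back to the route at 21.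

**Further compounds**

F1 | step 9 | (Z)-1,2-bis[(tert-butyldimethylsilyl)oxy]but-1-ene | CC/C(O[Si](C)(C)C(C)(C)C)=C/O[Si](C)(C)C(C)(C)C
F2 | step 9 | methyl (2Z,7S)-7-{2-[(tert-butyldimethylsilyl)oxy]-1-hydroxy-3-oxopentyl}-3,7,11-trimethyl-6-oxododeca-2,10-dienoate | CCC(=O)C(O[Si](C)(C)C(C)(C)C)C(O)[C@](C)(CCC=C(C)C)C(=O)CC/C(C)=C\C(=O)OC
F3 | step 10 | methyl (2Z)-5-[(6S)-4-[(tert-butyldimethylsilyl)oxy]-6-(4-chloro-4-methylpentyl)-2,6-dimethyl-3-oxocyclohexa-1,4-dien-1-yl]-3-methylpent-2-enoate | CC1=C(CC/C(C)=C\C(=O)OC)[C@@](C)(CCCC(C)(C)Cl)C=C(O[Si](C)(C)C(C)(C)C)C1=O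
F4 | step 14 | methyl (13Z)-6β,7β-dihydroxylabda-8,13-dien-15-oate | COC(=O)/C=C(/C)CCC1=C(C)[C@@H](O)[C@@H](O)[C@H]2C(C)(C)CCC[C@]12C
F5 | step 14 | methyl (13Z)-6β-hydroxy-7α-(4-nitrobenzoyloxy)labda-8,13-dien-15-oate | COC(=O)/C=C(/C)CCC1=C(C)[C@H](OC(=O)c3ccc(cc3)[N+](=O)[O-])[C@@H](O)[C@H]2C(C)(C)CCC[C@]12C
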